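Does it matter which end group is fed slowly, or does the charge tell the links at the end whatever the order?

| flask | first end groups | second end groups | protic impurity | remark | time |
|---|---|---|---|---|---|
| green | 0.20 M | 0.19 M | 0.060 M | run made earlier |  |
| ochre | 0.20 M | 0.19 M | 0.030 M | run made earlier |  |
| amber | 0.20 M | 0.19 M | 0.12 M | run made earlier |  |
| red | 0.20 M | 0.095 M | 0.060 M | run made earlier |  |
| summer | 0.20 M | 0.190 M (fed, over 50 s) | 0.0600 M | all else is in the flask from the start; the feed brings no volume worth counting | 2.0 min |
| autumn | 0.20 M (fed, over 50 s) | 0.190 M | 0.0600 M | all else is in the flask from the start; the feed brings no volume worth counting | 2.0 min |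
| midnight | 0.20 M | 0.190 M | 0.0600 M | everything together at the start | 2.0 min |

| run | time / s | links / % | first end groups / % |
|---|---|---|---|
| green | 10.0 | 76.4 | 3.5 |
| green | 25.0 | 71.3 | 4.4 |
| green | 40.0 | 68.5 | 0.4 |
| green | 60.0 | 65.1 | 1.3 |
| green | 90.0 | 61.9 | 0 |
| green | 120 | 63.7 | 0.7 |
| ochre | 10.0 | 78.4 | 7.2 |
| ochre | 12.0 | 76.2 | 6.0 |
| ochre | 20.0 | 71.7 | 4.3 |
| ochre | 40.0 | 67.0 | 2.9 |
| ochre | 60.0 | 64.6 | 0.4 |
| ochre | 90.0 | 61.4 | 0 |
| amber | 10.0 | 75.9 | 4.2 |
| amber | 20.0 | 69.4 | 2.5 |
| amber | 30.0 | 67.4 | 1.9 |
| amber | 50.0 | 66.4 | 0.5 |
| amber | 80.0 | 61.9 | 0 |
| amber | 90.0 | 59.9 | 0 |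
| red | 10.0 | 32.4 | 25.8 |
| red | 25.0 | 24.1 | 12.5 |
| red | 40.0 | 21.4 | 6.5 |
| red | 60.0 | 19.6 | 3.1 |
| red | 90.0 | 17.1 | 1.1 |

(standard deviation of a reading: 1 percentage point)

1. the flask with the highest amount of links, in percent of the first end groups charged ("all alike" if they lie within 1.5 percentage points) (summer / autumn / midnight / all alike)
2. final links, as a percentage of the first end groups charged, in summer
3. final links, as a percentage of the first end groups charged, in autumn
4. final links, as a percentage of the first end groups charged, in midnight

Two chemists disagree. The second holds that the charge tells the end. Green, ochre and amber, with protic impurity running from 0.030 M to 0.12 M, stand at 61.9%, 61.4% and 59.9% of links at 90.0 s, against a scatter of 1 percentage point. So summer, autumn and midnight, with equal charges, should come out alike, near green.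

The first chemist looks at red, which differs from green in the second end groups charged and reads 17.1% at that time. From this pair of readings she takes g = 94 points, the points of links won per equivalent of second end groups, an equivalent being as much as the first end groups charged. She calls g steep and takes links for the intermediate of a consecutive reaction, eaten by surplus first end groups. So for her the running ratio counts. At mid-feed summer has seen 0.475 equivalents, the ratio of red, while autumn's first end groups have met 1.90.

My own reckoning goes no further than her order: summer between red and green, autumn above green. The forecast, on her side, puts autumn highest, with 35% in summer, 70% in autumn and 62% in midnight: "Autumn keeps first end groups scarce against excess second end groups, which favours links".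

The flasks give 38.2% in summer, 68.1% in autumn and 61.9% in midnight, so autumn leads, and the forecast stands within its tolerance. The second chemist keeps the ground she argued from: midnight, with green's charges and everything together at the start, gives 61.9% where green reads 63.7% at 120 s, with a scatter of 1 point on that reading.

    first end groups + protic impurity → quenched substrate (k = 0.620 M⁻¹ s⁻¹)
    first end groups + second end groups ⇌ links + released group (K = 83.0, k = 53.0 M⁻¹ s⁻¹)
    released group → by-product carried off (k = 0.0260 s⁻¹)
    first end groups + links → side product (k = 0.500 M⁻¹ s⁻¹)

At g, autumn's gain over midnight, 6.2 points, is worth 0.0132 M of second end groups in the charge. The same g carries to a neighbour of autumn charged with 0.11 M of second end groups, all else held. Taking 0.400 equivalents from autumn's 68.1% leaves 30.4% of links. That neighbour gives 26.4% of links, with 54.9% in side product, a percentage in which each side product already counts as two.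

The numbers in the tables were generated by integration with constants of no real substance, and the scatter is random.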